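**Retrosynthetic overview**
1. The chain is numbered C1′–C9′ from the lactone. It is cut at the C5′–C6′ single bond, between the CH2 homoallylic to the C2′=C3′ alkene and the methyl-bearing sp2 carbon of the C6′=C7′ alkene. The bond is made by Ni-electrocatalytic decarboxylative alkenylation of a redox-active ester with an (E)-alkenyl iodide, a reductive union of two electrophiles.
2. Enabling feature: C5′ is an unfunctionalised primary CH2 and C6′ the fully substituted carbon of a trisubstituted E-alkene, each at least four bonds from the butenolide ring and from both furan rings. Neither has a polar handle, so C5′ is generated as a primary radical from a one-carbon-longer acid and C6′ is the iodine-bearing carbon of an (E)-2-iodo-2-alkene whose geometry is transferred.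
3. Left half: the C5 stereocentre comes from methyl (S)-glycidate, opened at CH2 by the alkenyl-copper reagent derived from hex-4-yn-1-ol (hydrozirconation/iodination sets the C2′=C3′ geometry). The terminal CH2OH becomes the acid, and the O-propanoate is the latent C2/C3 of the lactone.
4. Right half: both furan rings are bought (3-bromofuran, 4-bromo-2-furaldehyde) and joined through a carbinol that is deoxygenated. The pent-3-ynyl chain is attached by Negishi coupling and converted to the (E)-alkenyl iodide by hydrozirconation/iodination.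
5. Ring order: the furans come from commercial materials. The tetronic acid ring is the only ring made and is closed last by Dieckmann cyclisation (C3–C4 bond), so the acidic enol never needs protection.

Key step: step 13

Remark: the tetronic acid is taken as the 4-hydroxy-2(5H)-furanone tautomer drawn in the target structure.

**Step 1**
Reactants: 1 3-bromofuran; 2 4-bromofuran-2-carbaldehyde
Product: 4 (4-bromofuran-2-yl)(furan-3-yl)methanol (racemic), via furan-3-yllithium 3 (not isolated)
Conditions: 1, n-BuLi (1.05 equiv), THF, −78 °C; then 2, −78 °C; H2O quench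
Reagents that add atoms: none
Why: Bromine–lithium exchange followed by 1,2-addition to the aldehyde, which at −78 °C should outrun exchange with the C4–Br of 2 and migration of lithium to the furan α-position; the carbinol stereocentre is formed racemic and is removed in step 2.

**Step 2**
Reactants: 4 (4-bromofuran-2-yl)(furan-3-yl)methanol
Product: 5 4-bromo-2-(furan-3-ylmethyl)furan
Conditions: Et3SiH (4 equiv), CF3CO2H (3 equiv, slow addition), CH2Cl2, −40 → 0 °C; NaHCO3 work-up
Reagents that add atoms: none
Why: Ionic hydrogenation, in which the doubly furyl-stabilised carbenium ion forms at low temperature and should be trapped by excess silane faster than it alkylates another furan, the C4 bromine damping the acid sensitivity of the 2-substituted ring.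

**Step 3**
Reactants: 6 pent-3-yn-1-ol
Product: 7 5-iodopent-2-yne
Conditions: I2, PPh3, imidazole, CH2Cl2, 0 °C → rt
Reagents that add atoms: iodine, II
Why: Appel-type iodination of an unhindered primary alcohol by SN2 displacement of the alkoxyphosphonium ion; the internal alkyne is inert.

**Step 4**
Reactants: 7 5-iodopent-2-yne; 5 4-bromo-2-(furan-3-ylmethyl)furan
Product: 9 2-(furan-3-ylmethyl)-4-(pent-3-yn-1-yl)furan, via alkylzinc iodide 8 (not isolated)
Conditions: 7, Zn dust (activated), LiCl, THF, 40 °C; then 5, Pd(OAc)2 (2 mol %), SPhos (4 mol %), THF, rt → 50 °C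
Reagents that add atoms: none
Why: LiCl-promoted zinc insertion into the primary iodide followed by Negishi C(sp2)–C(sp3) coupling, in which the bulky biarylphosphine should make oxidative addition into the β-bromofuran and reductive elimination faster than β-hydride elimination.

**Step 5**
Reactants: 9 2-(furan-3-ylmethyl)-4-(pent-3-yn-1-yl)furan
Product: 11 2-(furan-3-ylmethyl)-4-[(3E)-4-iodopent-3-en-1-yl]furan, via alkenylzirconocene chloride 10 (not isolated)
Conditions: Cp2Zr(H)Cl (2.5 equiv), THF, 50 °C; then I2, THF, −20 → 0 °C; Na2S2O3/NaHCO3 work-up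
Reagents that add atoms: iodine, II
Why: Hydrozirconation–iodination, in which syn addition of Zr–H with excess Schwartz reagent under equilibrating conditions should place zirconium on the less hindered methyl-bearing carbon and iodinolysis with retention then fixes the E geometry (iodine trans to the chain CH2).

**Step 6**
Reactants: 12 hex-4-yn-1-ol
Product: 13 tert-butyl(hex-4-yn-1-yloxy)dimethylsilane
Conditions: TBSCl, imidazole, CH2Cl2, rt
Reagents that add atoms: tert-butyldimethylsilyl chloride, CC(C)(C)[Si](C)(C)Cl
Why: Standard imidazole-promoted silylation of a primary alcohol, which masks the hydroxyl against the organometallic steps that follow.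

**Step 7**
Reactants: 13 tert-butyl(hex-4-yn-1-yloxy)dimethylsilane
Product: 15 tert-butyl{[(4E)-5-iodohex-4-en-1-yl]oxy}dimethylsilane, via alkenylzirconocene chloride 14 (not isolated)
Conditions: Cp2Zr(H)Cl (2.5 equiv), THF, 50 °C; then I2, THF, −20 → 0 °C
Reagents that add atoms: iodine, II
Why: The same hydrozirconation–iodination as in step 5, with thermodynamic placement of zirconium at the methyl-bearing alkyne carbon and stereoretentive C–Zr to C–I exchange giving the E-iodide.

**Step 8**
Reactants: 15 tert-butyl{[(4E)-5-iodohex-4-en-1-yl]oxy}dimethylsilane; 16 methyl (2S)-oxirane-2-carboxylate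
Product: 19 methyl (2S,4E)-8-[(tert-butyldimethylsilyl)oxy]-2-hydroxy-4-methyloct-4-enoate, via alkenyllithium 17 (not isolated), via alkenylmagnesium bromide 18 (not isolated)
Conditions: 15 (1.3 equiv), t-BuLi (2.6 equiv), Et2O, −78 °C; MgBr2·OEt2 (1.4 equiv), −78 → −40 °C; CuI (10 mol %), then 16 (1.0 equiv), THF, −40 → −20 °C; H2O quench
Reagents that add atoms: none
Why: Iodine–lithium exchange with retention of alkene geometry, transmetallation to magnesium and copper-catalysed SN2 opening of the glycidic ester at its unsubstituted CH2 (organocuprate epoxide opening); the C2–O bond is not touched, so the S stereocentre is carried over unchanged from the chiral pool.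

**Step 9**
Reactants: 19 methyl (2S,4E)-8-[(tert-butyldimethylsilyl)oxy]-2-hydroxy-4-methyloct-4-enoate
Product: 20 methyl (2S,4E)-8-[(tert-butyldimethylsilyl)oxy]-4-methyl-2-(propanoyloxy)oct-4-enoate
Conditions: EtCOCl, pyridine, DMAP (cat.), CH2Cl2, 0 °C
Reagents that add atoms: propanoyl chloride, CCC(=O)Cl
Why: DMAP-catalysed O-acylation of the secondary alcohol, which breaks no bond to the stereocentre and installs the three carbons that become C2, C3 and the 3-methyl group of the lactone.

**Step 10**
Reactants: 20 methyl (2S,4E)-8-[(tert-butyldimethylsilyl)oxy]-4-methyl-2-(propanoyloxy)oct-4-enoate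
Product: 21 methyl (2S,4E)-8-hydroxy-4-methyl-2-(propanoyloxy)oct-4-enoate
Conditions: HF·pyridine, THF, 0 °C → rt
Reagents that add atoms: none
Why: Fluoride cleavage of the primary silyl ether under buffered, non-basic conditions, which should leave both esters and the α-stereocentre untouched.

**Step 11**
Reactants: 21 methyl (2S,4E)-8-hydroxy-4-methyl-2-(propanoyloxy)oct-4-enoate
Product: 22 (4E,7S)-8-methoxy-5-methyl-8-oxo-7-(propanoyloxy)oct-4-enoic acid
Conditions: TEMPO (0.2 equiv), PhI(OAc)2 (2.2 equiv), MeCN/H2O 1:1, rt
Reagents that add atoms: water, O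
Why: Oxoammonium (TEMPO/hypervalent iodine) oxidation of the primary alcohol through the aldehyde hydrate to the acid under near-neutral conditions compatible with the esters and the trisubstituted alkene.

**Step 12**
Reactants: 22 (4E,7S)-8-methoxy-5-methyl-8-oxo-7-(propanoyloxy)oct-4-enoic acid
Product: 23 1-(1,3-dioxoisoindolin-2-yl) 8-methyl (4E,7S)-5-methyl-7-(propanoyloxy)oct-4-enedioate
Conditions: N-hydroxyphthalimide, DIC, DMAP (cat.), CH2Cl2, rt; rapid filtration through silica
Reagents that add atoms: N-hydroxyphthalimide, O=C1c2ccccc2C(=O)N1O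
Why: Carbodiimide (Steglich-type) esterification gives the redox-active N-acyloxyphthalimide that arms the chain terminus for single-electron fragmentation.

**Step 13**
Reactants: 23 1-(1,3-dioxoisoindolin-2-yl) 8-methyl (4E,7S)-5-methyl-7-(propanoyloxy)oct-4-enedioate; 11 2-(furan-3-ylmethyl)-4-[(3E)-4-iodopent-3-en-1-yl]furan
Product: 24 methyl (2S,4E,8E)-11-[5-(furan-3-ylmethyl)furan-3-yl]-4,8-dimethyl-2-(propanoyloxy)undeca-4,8-dienoate
Conditions: 23 (1.5 equiv), 11 (1.0 equiv), NiCl2·6H2O (10 mol %), 2,2′-bipyridine (10 mol %), AgNO3 (0.3 equiv), LiCl, DMF, undivided cell, Mg(+)/RVC(−), constant current, rt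
Reagents that add atoms: none
Why: Cathodic reduction converts the bipyridine–Ni(II) precatalyst into low-valent nickel, which adds oxidatively into the C–I bond of 11 with retention of geometry, while single-electron reduction of 23 (by Ni(I) or at the silver-coated cathode) expels phthalimide anion and CO2 to leave the primary homoallylic radical; capture of this radical by the alkenyl–Ni(II) species and reductive elimination from Ni(III) forms the C(sp3)–C(sp2) bond, the magnesium anode supplying the electrons. The closest known reaction type is the nickel-electrocatalytic decarboxylative alkenylation of redox-active esters with alkenyl iodides on silver-modified cathodes, used to assemble polyene terpenoid chains, with reductive cross-electrophile coupling and decarboxylative Negishi alkenylation as its thermal relatives. No ring is closed and no stereocentre is formed; the E geometry of the C8=C9 alkene is controlled by the alkenyl iodide because oxidative addition and reductive elimination are stereoretentive, and the C2 stereocentre is remote from the radical and sees no base. The step needs cross- over homo-coupling selectivity, which the orthogonal activation modes of the two electrophiles (single-electron fragmentation for the ester, two-electron oxidative addition for the iodide) and the excess of 23 should secure. It also needs the radical to survive, which it should because the only alkene within reach is homoallylic (3-exo closure is reversible and unproductive) and the methyl ester, the propanoate and both furan rings are not reduced at the nickel potential.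

**Step 14**
Reactants: 24 methyl (2S,4E,8E)-11-[5-(furan-3-ylmethyl)furan-3-yl]-4,8-dimethyl-2-(propanoyloxy)undeca-4,8-dienoate
Product: 25 (5S)-5-{(2E,6E)-9-[5-(furan-3-ylmethyl)furan-3-yl]-2,6-dimethylnona-2,6-dien-1-yl}-4-hydroxy-3-methylfuran-2(5H)-one
Conditions: LiHMDS (3 equiv), THF, −78 → 0 °C; then 1 M HCl to pH 2–3
Reagents that add atoms: none
Why: Dieckmann cyclisation, in which the lithium enolate of the propanoate attacks the neighbouring methyl ester in a 5-exo-trig closure and loss of methoxide gives the stabilised lithium tetronate that drives the reaction; the S centre (C2 of 24, C5 of 25) should be retained because the propanoate CH2 is deprotonated and cyclises at low temperature faster than the C2 hydrogen is removed.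

**Compound list**
1 | 3-bromofuran | Brc1ccoc1 | starting material
2 | 4-bromofuran-2-carbaldehyde | O=Cc1cc(Br)co1 | starting material
3 | furan-3-yllithium | [Li]c1ccoc1 | intermediate
4 | (4-bromofuran-2-yl)(furan-3-yl)methanol, racemic | OC(c1ccoc1)c1cc(Br)co1 | intermediate
5 | 4-bromo-2-(furan-3-ylmethyl)furan | Brc1coc(Cc2ccoc2)c1 | intermediate
6 | pent-3-yn-1-ol | CC#CCCO | starting material
7 | 5-iodopent-2-yne | CC#CCCI | intermediate
8 | iodo(pent-3-yn-1-yl)zinc | CC#CCC[Zn]I | intermediate
9 | 2-(furan-3-ylmethyl)-4-(pent-3-yn-1-yl)furan | CC#CCCc1coc(Cc2ccoc2)c1 | intermediate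
10 | chloridobis(cyclopentadienyl){(2E)-5-[5-(furan-3-ylmethyl)furan-3-yl]pent-2-en-2-yl}zirconium (Cp rings drawn σ-bonded; Zr trans to the chain CH2) | C/C(=C\CCc1coc(Cc2ccoc2)c1)[Zr](Cl)(C1C=CC=C1)C1C=CC=C1 | intermediate
11 | 2-(furan-3-ylmethyl)-4-[(3E)-4-iodopent-3-en-1-yl]furan | C/C(I)=C\CCc1coc(Cc2ccoc2)c1 | intermediate
12 | hex-4-yn-1-ol | CC#CCCCO | starting material
13 | tert-butyl(hex-4-yn-1-yloxy)dimethylsilane | CC#CCCCO[Si](C)(C)C(C)(C)C | intermediate
14 | chloridobis(cyclopentadienyl){(2E)-6-[(tert-butyldimethylsilyl)oxy]hex-2-en-2-yl}zirconium (Cp rings drawn σ-bonded; Zr trans to the chain CH2) | C/C(=C\CCCO[Si](C)(C)C(C)(C)C)[Zr](Cl)(C1C=CC=C1)C1C=CC=C1 | intermediate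
15 | tert-butyl{[(4E)-5-iodohex-4-en-1-yl]oxy}dimethylsilane | C/C(I)=C\CCCO[Si](C)(C)C(C)(C)C | intermediate
16 | methyl (2S)-oxirane-2-carboxylate (methyl (S)-glycidate) | COC(=O)[C@@H]1CO1 | starting material
17 | {6-[(tert-butyldimethylsilyl)oxy]hex-2-en-2-yl}lithium, Li trans to the chain CH2 (geometry of 15 retained) | C/C([Li])=C\CCCO[Si](C)(C)C(C)(C)C | intermediate
18 | bromo{(2E)-6-[(tert-butyldimethylsilyl)oxy]hex-2-en-2-yl}magnesium | C/C([Mg]Br)=C\CCCO[Si](C)(C)C(C)(C)C | intermediate
19 | methyl (2S,4E)-8-[(tert-butyldimethylsilyl)oxy]-2-hydroxy-4-methyloct-4-enoate | COC(=O)[C@@H](O)C/C(C)=C/CCCO[Si](C)(C)C(C)(C)C | intermediate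
20 | methyl (2S,4E)-8-[(tert-butyldimethylsilyl)oxy]-4-methyl-2-(propanoyloxy)oct-4-enoate | CCC(=O)O[C@@H](C/C(C)=C/CCCO[Si](C)(C)C(C)(C)C)C(=O)OC | intermediate
21 | methyl (2S,4E)-8-hydroxy-4-methyl-2-(propanoyloxy)oct-4-enoate | CCC(=O)O[C@@H](C/C(C)=C/CCCO)C(=O)OC | intermediate
22 | (4E,7S)-8-methoxy-5-methyl-8-oxo-7-(propanoyloxy)oct-4-enoic acid | CCC(=O)O[C@@H](C/C(C)=C/CCC(=O)O)C(=O)OC | intermediate
23 | 1-(1,3-dioxoisoindolin-2-yl) 8-methyl (4E,7S)-5-methyl-7-(propanoyloxy)oct-4-enedioate | CCC(=O)O[C@@H](C/C(C)=C/CCC(=O)ON1C(=O)c2ccccc2C1=O)C(=O)OC | intermediate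
24 | methyl (2S,4E,8E)-11-[5-(furan-3-ylmethyl)furan-3-yl]-4,8-dimethyl-2-(propanoyloxy)undeca-4,8-dienoate | CCC(=O)O[C@@H](C/C(C)=C/CC/C(C)=C/CCc1coc(Cc2ccoc2)c1)C(=O)OC | intermediate
25 | (5S)-5-{(2E,6E)-9-[5-(furan-3-ylmethyl)furan-3-yl]-2,6-dimethylnona-2,6-dien-1-yl}-4-hydroxy-3-methylfuran-2(5H)-one | CC1=C(O)[C@H](C/C(C)=C/CC/C(C)=C/CCc2coc(Cc3ccoc3)c2)OC1=O | target

**Step count and risks**
Total: 14 steps. Longest linear sequence: 9 steps (steps 6–14, from hex-4-yn-1-ol); the furan branch contributes steps 1–5.

Most likely to fail: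

Step 13. The hindered α-methyl alkenyl iodide may undergo slow oxidative addition, so that homocoupling or protodeiodination of the iodide and reduction or dimerisation of the radical compete with cross-coupling; partial loss of alkene geometry at nickel is a second concern. The fallback sets out from 11 and 23 and comes back at 24. Compound 11 would be treated with t-BuLi (Et2O, −78 °C) to give the alkenyllithium F1, which ZnCl2 converts into the alkenylzinc chloride F2. F2 would then be coupled with 23 under Ni(acac)2/2,2′-bipyridine in THF/DMF at rt (redox-neutral decarboxylative Negishi-type alkenylation), which needs no electrolysis and no second electrophile.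

Step 2. Acid-induced oligomerisation, by Friedel–Crafts alkylation of a furan by the bis-furyl carbenium ion, or acid-induced furan ring opening may outrun hydride transfer. The fallback sets out from 4 and comes back at 5. Compound 4 would be oxidised with MnO2 (CH2Cl2, rt) to (4-bromofuran-2-yl)(furan-3-yl)methanone F3, and this would be reduced under Wolff–Kishner conditions (N2H4·H2O, KOH, diethylene glycol, 130 → 190 °C, Huang–Minlon procedure) through the hydrazone F4. The chemistry is base-mediated throughout, and furans tolerate base well.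

Step 8. The alkenyl-metal may attack the ester carbonyl, bromide from the magnesium salt may open the epoxide to a bromohydrin, or opening may occur at C2. The fallback sets out from 17 (made from 15 as in step 8) and comes back at 19.
- Alkenyllithium 17 would be trapped with paraformaldehyde to give (2E)-6-[(tert-butyldimethylsilyl)oxy]-2-methylhex-2-en-1-ol F5, which CBr4/PPh3 converts into the allylic bromide tert-butyl{[(4E)-6-bromo-5-methylhex-4-en-1-yl]oxy}dimethylsilane F6.
- The sodium enolate (NaHMDS, THF, −78 °C) of (4R)-4-benzyl-3-{[(4-methoxybenzyl)oxy]acetyl}-1,3-oxazolidin-2-one F7 would be alkylated with F6. F7 is prepared from (R)-4-benzyloxazolidin-2-one, n-BuLi and (4-methoxybenzyloxy)acetyl chloride. This auxiliary-controlled glycolate alkylation occurs on the enolate face opposite the benzyl group and sets the 2S centre, giving the imide (4R)-4-benzyl-3-[(2S,4E)-8-[(tert-butyldimethylsilyl)oxy]-2-[(4-methoxybenzyl)oxy]-4-methyloct-4-enoyl]-1,3-oxazolidin-2-one F8.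
- Methanolysis of F8 (MeMgBr/MeOH, 0 °C) would give methyl (2S,4E)-8-[(tert-butyldimethylsilyl)oxy]-2-[(4-methoxybenzyl)oxy]-4-methyloct-4-enoate F9, and DDQ (CH2Cl2/pH 7 buffer) would remove the 4-methoxybenzyl group to return 19.

**Further compounds**
F1 | step 13 | {5-[5-(furan-3-ylmethyl)furan-3-yl]pent-2-en-2-yl}lithium, Li trans to the chain CH2 | C/C([Li])=C\CCc1coc(Cc2ccoc2)c1
F2 | step 13 | chloro{(2E)-5-[5-(furan-3-ylmethyl)furan-3-yl]pent-2-en-2-yl}zinc | C/C([Zn]Cl)=C\CCc1coc(Cc2ccoc2)c1
F3 | step 2 | (4-bromofuran-2-yl)(furan-3-yl)methanone | O=C(c1ccoc1)c1cc(Br)co1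
F4 | step 2 | (4-bromofuran-2-yl)(furan-3-yl)methanone hydrazone | NN=C(c1ccoc1)c1cc(Br)co1
F5 | step 8 | (2E)-6-[(tert-butyldimethylsilyl)oxy]-2-methylhex-2-en-1-ol | OC/C(C)=C/CCCO[Si](C)(C)C(C)(C)C
F6 | step 8 | tert-butyl{[(4E)-6-bromo-5-methylhex-4-en-1-yl]oxy}dimethylsilane | BrC/C(C)=C/CCCO[Si](C)(C)C(C)(C)C
F7 | step 8 | (4R)-4-benzyl-3-{[(4-methoxybenzyl)oxy]acetyl}-1,3-oxazolidin-2-one | COc1ccc(COCC(=O)N2[C@H](Cc3ccccc3)COC2=O)cc1
F8 | step 8 | (4R)-4-benzyl-3-[(2S,4E)-8-[(tert-butyldimethylsilyl)oxy]-2-[(4-methoxybenzyl)oxy]-4-methyloct-4-enoyl]-1,3-oxazolidin-2-one | COc1ccc(CO[C@@H](C/C(C)=C/CCCO[Si](C)(C)C(C)(C)C)C(=O)N2[C@H](Cc3ccccc3)COC2=O)cc1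
F9 | step 8 | methyl (2S,4E)-8-[(tert-butyldimethylsilyl)oxy]-2-[(4-methoxybenzyl)oxy]-4-methyloct-4-enoate | COc1ccc(CO[C@@H](C/C(C)=C/CCCO[Si](C)(C)C(C)(C)C)C(=O)OC)cc1
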